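Assumption: the SMILES is read as an all-cis (2R,3R,4S)-7,3',4'-trihydroxyflavan-3-ol unit (rings A, B, C) bonded from C4 to C6 of (2R,3S)-catechin (rings D, E, F).

**Retrosynthetic overview**
1. Lower unit (rings D, E, F, bought with both stereocentres): (+)-catechin 1 → penta-O-benzyl ether 2 → 8-bromide 3 → 6-iodide 4, a C6 nucleophile with C8 blocked.
2. Upper ring A with C4 and O1: 2,4-dihydroxybenzaldehyde 5 as bis-carbonate 6. Upper ring B with C2 and C3: 3,4-bis(benzyloxy)benzaldehyde 7 → alkyne 8 → (Z)-enol benzoate 9.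
3. Key disconnection: Grignard reagent 10 (from 4) adds to 6 (alkoxide 11, which makes the C4–C6 bond between the units) and gives o-quinone methide 12. Its [4+2] cycloaddition with 9 closes upper ring C of 13 across O1–C2 and C3–C4.
4. Methanolysis of benzoate and carbonate (14), then one hydrogenolysis of seven benzyl ethers and the C8–Br bond, gives target 15.
5. Ring order: rings A, B, D, E and F are bought; ring C is the only ring made and is made last. The upper all-cis array comes from the Z-alkene and the endo transition state. Its absolute sense is not induced by the remote catechin stereocentres (expect about 1:1), so it is secured by separating the two all-cis diastereomers at 13.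

**Route**

Step 1
Reactants: 1 (+)-catechin
Product: 2 penta-O-benzyl-(+)-catechin
Conditions: NaH (6 equiv), BnBr (6 equiv), DMF, 0 °C → rt
Reagents that add atoms: benzyl bromide BrCc1ccccc1
Why: Williamson ether synthesis in which the four phenoxides and the 3-alkoxide are O-benzylated by SN2 at low temperature, leaving C2 and C3 untouched.

Step 2
Reactants: 2 penta-O-benzyl-(+)-catechin
Product: 3 8-bromo-penta-O-benzylcatechin
Conditions: NBS (1.05 equiv), CH2Cl2, −78 °C → rt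
Reagents that add atoms: N-bromosuccinimide O=C1CCC(=O)N1Br
Why: Electrophilic aromatic bromination of the phloroglucinol-type ring D goes to C8, the preferred site in O-benzylated catechins, and so blocks that position.

Step 3
Reactants: 3 8-bromo-penta-O-benzylcatechin
Product: 4 8-bromo-6-iodo-penta-O-benzylcatechin
Conditions: NIS (1.2 equiv), TFA (cat.), CH2Cl2–MeCN, 0 °C → rt, dark
Reagents that add atoms: N-iodosuccinimide O=C1CCC(=O)N1I
Why: Electrophilic aromatic iodination can only take the one free position (C6) of the most electron-rich ring, installing a C–I bond that exchanges with magnesium far faster than the C–Br bond.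

Step 4
Reactants: 5 2,4-dihydroxybenzaldehyde
Product: 6 2,4-bis[(tert-butoxycarbonyl)oxy]benzaldehyde
Conditions: Boc2O (2.2 equiv), DMAP (5 mol%), i-Pr2NEt (0.2 equiv), THF, 0 °C → rt
Reagents that add atoms: di-tert-butyl dicarbonate CC(C)(C)OC(=O)OC(=O)OC(C)(C)C
Why: DMAP-catalysed O-acylation of both phenols gives the aryl carbonates, the ortho one later acting as the transferable group that unmasks the o-quinone methide.

Step 5
Reactants: 7 3,4-bis(benzyloxy)benzaldehyde
Product: 8 1,2-bis(benzyloxy)-4-ethynylbenzene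
Conditions: dimethyl (1-diazo-2-oxopropyl)phosphonate, K2CO3, MeOH, rt
Reagents that add atoms: dimethyl (1-diazo-2-oxopropyl)phosphonate CC(=O)C(=[N+]=[N-])P(=O)(OC)OC
Why: Ohira–Bestmann (Seyferth–Gilbert) homologation converts the aldehyde into the terminal alkyne with one added carbon under mild base that benzyl ethers tolerate.

Step 6
Reactants: 8 1,2-bis(benzyloxy)-4-ethynylbenzene
Product: 9 (Z)-2-[3,4-bis(benzyloxy)phenyl]ethenyl benzoate
Conditions: PhCO2H (1.2 equiv), [RuCl2(p-cymene)]2 (1 mol%), P(4-ClC6H4)3 (3 mol%), DMAP (4 mol%), toluene, 60 °C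
Reagents that add atoms: benzoic acid OC(=O)c1ccccc1
Why: Ruthenium-catalysed anti-Markovnikov hydro-oxycarbonylation of a terminal alkyne runs through a ruthenium vinylidene and delivers the (Z)-enol ester.

Step 7
Reactants: 4 8-bromo-6-iodo-penta-O-benzylcatechin, 6 2,4-bis[(tert-butoxycarbonyl)oxy]benzaldehyde, 9 (Z)-2-[3,4-bis(benzyloxy)phenyl]ethenyl benzoate
Product: 13 (2R,3R,4S)-2-[3,4-bis(benzyloxy)phenyl]-4-(8-bromo-penta-O-benzylcatechin-6-yl)-7-[(tert-butoxycarbonyl)oxy]chroman-3-yl benzoate, via aryl Grignard reagent 10 (not isolated), via magnesium benzhydrolate 11 (not isolated), via o-quinone methide 12 (not isolated)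
Conditions: 4, i-PrMgCl·LiCl (1.05 equiv), THF, 0 °C, 1 h; add to 6 (1.1 equiv), THF, −78 → −20 °C; then 9 (3 equiv), −20 → 50 °C, 16 h; aq. NH4Cl; SiO2 (diastereomers separated)
Reagents that add atoms: none
Why: Iodine–magnesium exchange, 1,2-addition to the aldehyde, O-to-O Boc transfer and loss of tert-butyl carbonate give the E-configured o-quinone methide, which closes ring C in an inverse-electron-demand hetero-Diels–Alder reaction in which the p-alkoxyphenyl group of the alkene directs O1 to C2, the Z geometry is kept (2,3-cis) and the endo transition state places both alkene substituents cis to the C4 aryl group (all-cis), the two faces of the planar diene giving two all-cis diastereomers of which the (2R,3R,4S) one is kept.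

Step 8
Reactants: 13 all-cis cycloadduct
Product: 14 (2R,3R,4S)-2-[3,4-bis(benzyloxy)phenyl]-4-(8-bromo-penta-O-benzylcatechin-6-yl)chroman-3,7-diol
Conditions: K2CO3 (0.5 equiv), MeOH–THF 1:1, rt → 40 °C; AcOH quench
Reagents that add atoms: none
Why: Base-catalysed transesterification with methanol removes the benzoate and the aryl tert-butyl carbonate, while benzyl ethers, the aryl bromide and all stereocentres (none is alpha to a carbonyl) are untouched.

Step 9
Reactants: 14 heptabenzyl bromo diol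
Product: 15 target, (2R,3R,4S)-2-(3,4-dihydroxyphenyl)-4-[(2R,3S)-2-(3,4-dihydroxyphenyl)-3,5,7-trihydroxychroman-6-yl]chroman-3,7-diol
Conditions: H2 (1 atm), 20% Pd(OH)2/C, Et3N (1.5 equiv), THF–MeOH–H2O, rt; filter; Sephadex LH-20, freeze-dry
Reagents that add atoms: none
Why: Heterogeneous catalytic hydrogenolysis cleaves the seven benzyl ethers and the aryl C–Br bond in one operation (Et3N takes up HBr) and leaves the cyclic benzylic C2–O1 bonds and the C4–aryl bond intact.

**Compound list**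
1 | (+)-catechin, (2R,3S)-2-(3,4-dihydroxyphenyl)chroman-3,5,7-triol | c1c(O)cc2c(c1O)C[C@H](O)[C@@H](c1ccc(O)c(O)c1)O2 | starting material
2 | penta-O-benzyl-(+)-catechin, (2R,3S)-3,5,7-tris(benzyloxy)-2-[3,4-bis(benzyloxy)phenyl]chroman | c1c(OCc3ccccc3)cc2c(c1OCc1ccccc1)C[C@H](OCc1ccccc1)[C@@H](c1ccc(OCc3ccccc3)c(OCc3ccccc3)c1)O2 | intermediate
3 | 8-bromo-penta-O-benzylcatechin | c1c(OCc3ccccc3)c(Br)c2c(c1OCc1ccccc1)C[C@H](OCc1ccccc1)[C@@H](c1ccc(OCc3ccccc3)c(OCc3ccccc3)c1)O2 | intermediate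
4 | 8-bromo-6-iodo-penta-O-benzylcatechin | Ic1c(OCc3ccccc3)c(Br)c2c(c1OCc1ccccc1)C[C@H](OCc1ccccc1)[C@@H](c1ccc(OCc3ccccc3)c(OCc3ccccc3)c1)O2 | intermediate
5 | 2,4-dihydroxybenzaldehyde | O=Cc1ccc(O)cc1O | starting material
6 | 2,4-bis[(tert-butoxycarbonyl)oxy]benzaldehyde | O=Cc1ccc(OC(=O)OC(C)(C)C)cc1OC(=O)OC(C)(C)C | intermediate
7 | 3,4-bis(benzyloxy)benzaldehyde | O=Cc1ccc(OCc2ccccc2)c(OCc2ccccc2)c1 | starting material
8 | 1,2-bis(benzyloxy)-4-ethynylbenzene | C#Cc1ccc(OCc2ccccc2)c(OCc2ccccc2)c1 | intermediate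
9 | (Z)-2-[3,4-bis(benzyloxy)phenyl]ethenyl benzoate | O=C(O/C=C\c1ccc(OCc2ccccc2)c(OCc2ccccc2)c1)c1ccccc1 | intermediate
10 | (8-bromo-penta-O-benzylcatechin-6-yl)magnesium chloride (LiCl complex), not isolated | Cl[Mg]c1c(OCc3ccccc3)c(Br)c2c(c1OCc1ccccc1)C[C@H](OCc1ccccc1)[C@@H](c1ccc(OCc3ccccc3)c(OCc3ccccc3)c1)O2 | intermediate
11 | chloromagnesium (8-bromo-penta-O-benzylcatechin-6-yl){2,4-bis[(tert-butoxycarbonyl)oxy]phenyl}methanolate, both carbinol epimers, not isolated | Cl[Mg]OC(c1ccc(OC(=O)OC(C)(C)C)cc1OC(=O)OC(C)(C)C)c1c(OCc3ccccc3)c(Br)c2c(c1OCc1ccccc1)C[C@H](OCc1ccccc1)[C@@H](c1ccc(OCc3ccccc3)c(OCc3ccccc3)c1)O2 | intermediate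
12 | (6E)-6-[(8-bromo-penta-O-benzylcatechin-6-yl)methylidene]-3-[(tert-butoxycarbonyl)oxy]cyclohexa-2,4-dien-1-one (o-quinone methide), not isolated | O=C1C=C(OC(=O)OC(C)(C)C)C=C/C1=C\c1c(OCc3ccccc3)c(Br)c2c(c1OCc1ccccc1)C[C@H](OCc1ccccc1)[C@@H](c1ccc(OCc3ccccc3)c(OCc3ccccc3)c1)O2 | intermediate
13 | (2R,3R,4S)-2-[3,4-bis(benzyloxy)phenyl]-4-[(2R,3S)-3,5,7-tris(benzyloxy)-2-[3,4-bis(benzyloxy)phenyl]-8-bromochroman-6-yl]-7-[(tert-butoxycarbonyl)oxy]chroman-3-yl benzoate (upper ring all-cis) | CC(C)(C)OC(=O)Oc1ccc2c(c1)O[C@H](c1ccc(OCc3ccccc3)c(OCc3ccccc3)c1)[C@H](OC(=O)c1ccccc1)[C@@H]2c1c(OCc3ccccc3)c(Br)c2c(c1OCc1ccccc1)C[C@H](OCc1ccccc1)[C@@H](c1ccc(OCc3ccccc3)c(OCc3ccccc3)c1)O2 | intermediate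
14 | (2R,3R,4S)-2-[3,4-bis(benzyloxy)phenyl]-4-[(2R,3S)-3,5,7-tris(benzyloxy)-2-[3,4-bis(benzyloxy)phenyl]-8-bromochroman-6-yl]chroman-3,7-diol | Oc1ccc2c(c1)O[C@H](c1ccc(OCc3ccccc3)c(OCc3ccccc3)c1)[C@H](O)[C@@H]2c1c(OCc3ccccc3)c(Br)c2c(c1OCc1ccccc1)C[C@H](OCc1ccccc1)[C@@H](c1ccc(OCc3ccccc3)c(OCc3ccccc3)c1)O2 | intermediate
15 | (2R,3R,4S)-2-(3,4-dihydroxyphenyl)-4-[(2R,3S)-2-(3,4-dihydroxyphenyl)-3,5,7-trihydroxychroman-6-yl]chroman-3,7-diol, CNP0141631.2 | Oc1ccc2c(c1)O[C@H](c1ccc(O)c(O)c1)[C@H](O)[C@@H]2c1c(O)cc2c(c1O)C[C@H](O)[C@@H](c1ccc(O)c(O)c1)O2 | target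

**Count**
Total steps: 9. Longest linear sequence: 6 (steps 1, 2, 3, 7, 8, 9 from (+)-catechin).

**Steps most likely to fail**

Step 7 is the highest risk. The enol benzoate is only a styrene-grade nucleophile and the o-quinone methide is hindered by the doubly ortho-substituted ring D. Benzoyl transfer to the magnesium tert-butoxide formed in the flask may eat the alkene. The reversed (isoflavan-type) regiochemistry and an eroded endo or Z outcome are possible. Because the catechin stereocentres are remote, facial selectivity is expected near 1:1, so the yield of 13 is capped near 50% and the two all-cis diastereomers must be separated and assigned (CD, or X-ray of a derivative). The fallback sets out from 4, 6 and 8 and uses the same o-quinone methide 12. It is trapped with alkyne 8 (MgBr2·OEt2, toluene, 60 °C) in a [4+2] cycloaddition that gives the 4H-chromene F1 as two C4 epimers, which are separated. Hydroboration–oxidation (BH3·THF, then NaBO3·4H2O) puts boron on C3 anti to the C4 aryl group and gives the 2,3-trans-3,4-trans alcohol F2. Dess–Martin periodinane gives the flavan-3-one F3. LiBH(s-Bu)3 at −78 °C adds hydride anti to both aryl groups and gives the all-cis alcohol F4. The conditions of step 8 cleave its carbonate, and the route is rejoined at 14.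

Step 3 is the second risk. C6 sits between two benzyloxy groups, so iodination may be slow or may stray to ring E, and the later iodine–magnesium exchange on so electron-rich an iodide may stall. The fallback sets out from 3. Vilsmeier–Haack formylation (POCl3, DMF, 60 °C) gives the 6-carbaldehyde F5. The phenol partner tert-butyl 3-hydroxyphenyl carbonate F6 (from resorcinol and one equivalent of Boc2O) is converted into its bromomagnesium phenoxide (EtMgBr, toluene). It adds ortho-selectively to F5 through a chelated transition state and gives the 2-hydroxybenzhydrol F7. Warming F7 with 9 (toluene, 80 °C) expels water, and the route is rejoined at o-quinone methide 12 and from there at 13.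

Step 9 is the third risk. Seven benzyl ethers and a hindered aryl bromide must go in one pot; debromination may lag, and the free all-cis polyphenol is air-sensitive. The fallback sets out from 14. Bu3SnH with AIBN (toluene, 90 °C) removes bromine first and gives the debrominated heptabenzyl ether F8. BCl3 with pentamethylbenzene (CH2Cl2, −78 °C) then cleaves all benzyl ethers without hydrogen or metal, and the route is rejoined at 15.

Further compounds
F1 | step 7 | tert-butyl (4S)-2-[3,4-bis(benzyloxy)phenyl]-4-(8-bromo-penta-O-benzylcatechin-6-yl)-4H-chromen-7-yl carbonate | CC(C)(C)OC(=O)Oc1ccc2c(c1)OC(c1ccc(OCc3ccccc3)c(OCc3ccccc3)c1)=C[C@@H]2c1c(OCc3ccccc3)c(Br)c2c(c1OCc1ccccc1)C[C@H](OCc1ccccc1)[C@@H](c1ccc(OCc3ccccc3)c(OCc3ccccc3)c1)O2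
F2 | step 7 | tert-butyl (2R,3S,4S)-2-[3,4-bis(benzyloxy)phenyl]-4-(8-bromo-penta-O-benzylcatechin-6-yl)-3-hydroxychroman-7-yl carbonate (2,3-trans-3,4-trans) | CC(C)(C)OC(=O)Oc1ccc2c(c1)O[C@H](c1ccc(OCc3ccccc3)c(OCc3ccccc3)c1)[C@@H](O)[C@@H]2c1c(OCc3ccccc3)c(Br)c2c(c1OCc1ccccc1)C[C@H](OCc1ccccc1)[C@@H](c1ccc(OCc3ccccc3)c(OCc3ccccc3)c1)O2
F3 | step 7 | tert-butyl 2,4-cis-2-[3,4-bis(benzyloxy)phenyl]-4-(8-bromo-penta-O-benzylcatechin-6-yl)-3-oxochroman-7-yl carbonate | CC(C)(C)OC(=O)Oc1ccc2c(c1)O[C@H](c1ccc(OCc3ccccc3)c(OCc3ccccc3)c1)C(=O)[C@@H]2c1c(OCc3ccccc3)c(Br)c2c(c1OCc1ccccc1)C[C@H](OCc1ccccc1)[C@@H](c1ccc(OCc3ccccc3)c(OCc3ccccc3)c1)O2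
F4 | step 7 | tert-butyl (2R,3R,4S)-2-[3,4-bis(benzyloxy)phenyl]-4-(8-bromo-penta-O-benzylcatechin-6-yl)-3-hydroxychroman-7-yl carbonate (all-cis) | CC(C)(C)OC(=O)Oc1ccc2c(c1)O[C@H](c1ccc(OCc3ccccc3)c(OCc3ccccc3)c1)[C@H](O)[C@@H]2c1c(OCc3ccccc3)c(Br)c2c(c1OCc1ccccc1)C[C@H](OCc1ccccc1)[C@@H](c1ccc(OCc3ccccc3)c(OCc3ccccc3)c1)O2
F5 | step 3 | 8-bromo-penta-O-benzylcatechin-6-carbaldehyde | O=Cc1c(OCc3ccccc3)c(Br)c2c(c1OCc1ccccc1)C[C@H](OCc1ccccc1)[C@@H](c1ccc(OCc3ccccc3)c(OCc3ccccc3)c1)O2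
F6 | step 3 | tert-butyl 3-hydroxyphenyl carbonate | CC(C)(C)OC(=O)Oc1cccc(O)c1
F7 | step 3 | (8-bromo-penta-O-benzylcatechin-6-yl){4-[(tert-butoxycarbonyl)oxy]-2-hydroxyphenyl}methanol, both carbinol epimers | OC(c1ccc(OC(=O)OC(C)(C)C)cc1O)c1c(OCc3ccccc3)c(Br)c2c(c1OCc1ccccc1)C[C@H](OCc1ccccc1)[C@@H](c1ccc(OCc3ccccc3)c(OCc3ccccc3)c1)O2
F8 | step 9 | (2R,3R,4S)-2-[3,4-bis(benzyloxy)phenyl]-4-[(2R,3S)-3,5,7-tris(benzyloxy)-2-[3,4-bis(benzyloxy)phenyl]chroman-6-yl]chroman-3,7-diol | Oc1ccc2c(c1)O[C@H](c1ccc(OCc3ccccc3)c(OCc3ccccc3)c1)[C@H](O)[C@@H]2c1c(OCc3ccccc3)cc2c(c1OCc1ccccc1)C[C@H](OCc1ccccc1)[C@@H](c1ccc(OCc3ccccc3)c(OCc3ccccc3)c1)O2
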